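The ten-membered carbocycle is not closed end to end. The homoallylic alcohol C6(OH)–C7–C11=C13 of the ten-membered ring is the retron of a [2,3]-Wittig shift in a C6–O–C13 propargyl allyl ether, so the ring is made thirteen-membered first and then contracted. In one operation the shift forms C6–C7, creates the C11=C13 methylene, sets C6 and C7 and leaves a C4≡C5 alkyne that later becomes the C4=C5 alkene carrying C15. The precursor is a macrocyclic ether with (Z)-C1=C10, ring-trans C7=C11 and silyl ethers at C2, C8 and C12; C8 is carried as its epimer and inverted in the last step.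

Key step: step 19

Remark (labels): atoms carry the germacrane labels C1 to C15 of the target in every compound (C14 = methyl on C10, C15 on C4, C12 and C13 on C11), and stereodescriptors are quoted with these labels; TES = triethylsilyl, TBS = tert-butyldimethylsilyl, PMB = 4-methoxybenzyl.

Remark (assumption on the face of the shift): ring carbon C9 must lie gauche to the forming C6–C7 bond and C8–H eclipses C7=C11 (allylic 1,3-strain against C12), so C6 is taken to arrive anti to the C8–O bond, which leaves O8 trans to C11; the ether is therefore built as the C8 epimer (8S) and C8 is inverted in step 27.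

Remark (geometry): in compounds 8 to 24 C8 is trans to C13 across C7=C11 (trans within the large ring), whatever CIP letter the C12 and C13 substituents give; C4=C5 of the target is likewise trans in the ring although its descriptor is Z.

Step 1
Reactants: 1 propargyl alcohol
Product: 2 triethyl(prop-2-yn-1-yloxy)silane
Conditions: Et3SiCl, imidazole, CH2Cl2, 0 °C to rt
Reagents that add atoms: triethylsilyl chloride, CC[Si](Cl)(CC)CC
Why: Silyl ether formation on a primary alcohol is routine, and the TES group on the future C12 oxygen survives bases, cuprates and hydrides until its planned removal in step 23.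

Step 2
Reactants: 2 triethyl(prop-2-yn-1-yloxy)silane
Product: 3 methyl 4-(triethylsilyloxy)but-2-ynoate
Conditions: n-BuLi, THF, −78 °C; ClCO2Me, −78 to 0 °C
Reagents that add atoms: methyl chloroformate, COC(=O)Cl
Why: Deprotonation of the terminal alkyne and C-acylation of the acetylide (acetylide carboxylation) give the ynoate that holds C8 (ester carbon), C7, C11 and C12.

Step 3
Reactants: 4 (tributylstannyl)methanol
Product: 5 tributyl[(4-methoxybenzyloxy)methyl]stannane
Conditions: NaH, 4-methoxybenzyl chloride, Bu4NI (5 mol %), THF–DMF, 0 °C to rt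
Reagents that add atoms: 4-methoxybenzyl chloride, COc1ccc(CCl)cc1
Why: Williamson etherification of the stannyl carbinol gives a storable source of an alkoxymethyl carbanion by tin–lithium exchange.

Step 4
Reactants: 5 tributyl[(4-methoxybenzyloxy)methyl]stannane; 3 methyl 4-(triethylsilyloxy)but-2-ynoate
Product: 8 methyl (Z)-4-(4-methoxybenzyloxy)-3-(triethylsilyloxymethyl)but-2-enoate, via (4-methoxybenzyloxy)methyllithium 6 (not isolated), via lithium bis[(4-methoxybenzyloxy)methyl]cuprate 7 (not isolated)
Conditions: 5 (2.2 equiv), n-BuLi, THF, −78 °C; CuBr·SMe2 (1.1 equiv), −78 to −40 °C; 3, −78 °C; MeOH then aq NH4Cl at −78 °C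
Reagents that add atoms: none
Why: Tin–lithium exchange and transmetalation to copper give a homocuprate whose syn carbocupration of the ynoate (organocuprate conjugate addition) and cold protonation put the new C13 arm cis to the C7 hydrogen, so the C12 arm ends up cis to the ester carbon C8 and the two oxygenated arms on C11 are differentiated with defined geometry.

Step 5
Reactants: 8 methyl (Z)-4-(4-methoxybenzyloxy)-3-(triethylsilyloxymethyl)but-2-enoate
Product: 9 (Z)-4-(4-methoxybenzyloxy)-3-(triethylsilyloxymethyl)but-2-en-1-ol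
Conditions: i-Bu2AlH (2.2 equiv), CH2Cl2, −78 °C; aq potassium sodium tartrate
Reagents that add atoms: none
Why: 1,2-Reduction of the α,β-unsaturated ester with a dialkylaluminium hydride at low temperature (ester to allylic alcohol) leaves the ethers and the alkene geometry untouched.

Step 6
Reactants: 9 (Z)-4-(4-methoxybenzyloxy)-3-(triethylsilyloxymethyl)but-2-en-1-ol
Product: 10 (Z)-4-(4-methoxybenzyloxy)-3-(triethylsilyloxymethyl)but-2-enal
Conditions: activated MnO2, CH2Cl2, rt
Reagents that add atoms: none
Why: Activated MnO2 oxidises primary allylic alcohols under neutral conditions (allylic oxidation), and the enal is used at once so that the two arms on C11 cannot equilibrate.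

Step 7
Reactants: 10 (Z)-4-(4-methoxybenzyloxy)-3-(triethylsilyloxymethyl)but-2-enal; 11 allenylboronic acid pinacol ester
Product: 12 (8S)-enynol
Conditions: (S)-3,3′-bis(2,4,6-triisopropylphenyl)-1,1′-binaphthyl-2,2′-diyl hydrogen phosphate (10 mol %), 4 Å molecular sieves, toluene, −30 °C
Reagents that add atoms: none
Why: Chiral phosphoric acid-catalysed propargylboration of the enal by the allenylboronate (SE2′ addition through a six-membered chair) creates C8, the (S)-acid being chosen by analogy with aryl and alkenyl aldehydes to give the (8S) carbinol wanted for step 19; the sense is to be confirmed by NMR of the two α-methoxy-α-trifluoromethylphenylacetates and the antipodal acid used if it proves opposite.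

Step 8
Reactants: 12 (8S)-enynol
Product: 13 (8S)-enyne TBS ether
Conditions: t-BuMe2SiOTf, 2,6-lutidine, CH2Cl2, −78 °C
Reagents that add atoms: tert-butyldimethylsilyl trifluoromethanesulfonate, CC(C)(C)[Si](C)(C)OS(=O)(=O)C(F)(F)F
Why: Silylation of the secondary alcohol with a silyl triflate and a hindered base (silyl ether formation) is fast at −78 °C and leaves the TES ether and the alkyne untouched.

Step 9
Reactants: 13 (8S)-enyne TBS ether
Product: 14 (8S)-ynoate
Conditions: n-BuLi (1.05 equiv), THF, −78 °C; ClCO2Me, −78 to 0 °C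
Reagents that add atoms: methyl chloroformate, COC(=O)Cl
Why: As in step 2 the lithium acetylide is acylated by the chloroformate (acetylide carboxylation), one equivalent of base at −78 °C touching only the alkyne C–H.

Step 10
Reactants: 14 (8S)-ynoate
Product: 15 (8S)-(1Z)-dienoate
Conditions: Me2CuLi (from MeLi and CuI), THF, −78 °C; MeOH then aq NH4Cl at −78 °C
Reagents that add atoms: lithium dimethylcuprate, [Li+].C[Cu-]C
Why: syn-Carbocupration of the ynoate and protonation at −78 °C (organocuprate conjugate addition) put the new methyl C14 cis to the C1 hydrogen, hence C9 cis to the ester carbon C2, which is the (Z)-C1=C10 geometry of the target.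

Step 11
Reactants: 15 (8S)-(1Z)-dienoate
Product: 16 (8S)-dienol
Conditions: i-Bu2AlH (2.2 equiv), CH2Cl2, −78 °C; aq potassium sodium tartrate
Reagents that add atoms: none
Why: The same ester-to-allylic-alcohol reduction as in step 5 is used, the silyl and benzyl ethers being inert to the hydride at −78 °C.

Step 12
Reactants: 16 (8S)-dienol
Product: 17 (8S)-dienal
Conditions: activated MnO2, CH2Cl2, rt
Reagents that add atoms: none
Why: Allylic oxidation with MnO2 as in step 6 gives the (Z)-enal without isomerisation of either trisubstituted alkene when the product is used directly.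

Step 13
Reactants: 17 (8S)-dienal; 11 allenylboronic acid pinacol ester
Product: 18 (2S,8S)-dienynol
Conditions: (S)-3,3′-bis(2,4,6-triisopropylphenyl)-1,1′-binaphthyl-2,2′-diyl hydrogen phosphate (10 mol %), 4 Å molecular sieves, toluene, −30 °C
Reagents that add atoms: none
Why: A second catalytic propargylboration with the same (S)-acid creates C2 with the (S) configuration of the target by reagent control, the remote C8 centre having little influence, and the assignment is checked as in step 7.

Step 14
Reactants: 18 (2S,8S)-dienynol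
Product: 19 C2 TES ether
Conditions: Et3SiCl, imidazole, DMF, 0 °C
Reagents that add atoms: triethylsilyl chloride, CC[Si](Cl)(CC)CC
Why: Silyl ether formation gives C2 the same group as the C12 oxygen, so that both are released together in step 23, and removes the only O–H before the strong bases of steps 17 to 19.

Step 15
Reactants: 19 C2 TES ether
Product: 20 C13 alcohol
Conditions: 2,3-dichloro-5,6-dicyano-1,4-benzoquinone (1.2 equiv), CH2Cl2–pH 7 buffer, 0 °C
Reagents that add atoms: none
Why: Oxidative cleavage of the PMB ether by the quinone (benzylic hydride abstraction and hydrolysis of the hemiacetal) frees only the C13 hydroxyl and leaves the three silyl ethers in place under buffered conditions.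

Step 16
Reactants: 20 C13 alcohol
Product: 22 C13 chloride, via allylic mesylate 21 (not isolated)
Conditions: MsCl, LiCl, 2,4,6-collidine, DMF, 0 °C
Reagents that add atoms: lithium chloride, [Li+].[Cl-]
Why: Mesylation in the presence of chloride converts the primary allylic alcohol into the allylic chloride by SN2 displacement, without allylic transposition because C7 is the more hindered terminus and without forming an alkoxide next to the C12 silyl ether.

Step 17
Reactants: 22 C13 chloride
Product: 23 chloro propargylic alcohol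
Conditions: lithium diisopropylamide (1.05 equiv), THF, −78 °C; paraformaldehyde, −78 °C to rt; aq NH4Cl
Reagents that add atoms: paraformaldehyde (reacts as formaldehyde), C=O
Why: The lithium acetylide adds to formaldehyde (alkyne hydroxymethylation) to install C6, and in THF without polar additives it does not alkylate the allylic chloride.

Step 18
Reactants: 23 chloro propargylic alcohol
Product: 24 thirteen-membered propargyl allyl ether
Conditions: EtMgBr (1.1 equiv), THF, 0 °C; slow addition to THF–HMPA at 65 °C (final 0.003 M)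
Reagents that add atoms: none
Why: Intramolecular Williamson etherification of the propargylic magnesium alkoxide with the primary allylic chloride under high dilution closes the strain-free thirteen-membered ring, the oxygen nucleophile being far from every silyl ether so that no silyl migration can scramble C12 and C13.

Step 19
Reactants: 24 thirteen-membered propargyl allyl ether
Product: 25 ten-membered cycloalkenynol
Conditions: 2,2,6,6-tetramethylpiperidine, n-BuLi, THF, 0 °C; 24, THF, −78 to −30 °C; aq NH4Cl
Reagents that add atoms: none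
Why: The amide base removes a proton from C6, the one carbon that is both propargylic and ether-bound, and the carbanion bonds to C7 through a five-membered envelope (C6, O, C13, C11, C7) while O–C13 breaks and C11=C13 forms, a concerted suprafacial [2,3]-Wittig shift. The closest known reaction type is the [2,3]-Wittig ring contraction of macrocyclic propargyl allyl ethers to cycloalkynols. The ten-membered carbocycle is closed by contraction of the thirteen-membered ether, the new bond joining two ring atoms that stand 1,5 across the oxygen bridge, not by an exo or endo closure of an open chain. C6 and C7 are set relative to each other by the geometry of C7=C11 (C8 trans to C13) with the alkynyl arm exo on the envelope, which puts O6 trans to C11 as the trans-lactone needs. Their absolute sense is set by C8: C8–H eclipses the alkene to avoid strain against C12, ring carbon C9 lies gauche to the new bond and C6 arrives anti to the C8–O bond, so the (8S) ether should give the (6S,7S) alcohol 25, which has the C6 and C7 arrangement of the target. The step needs deprotonation at C6 and not at C13 or C3, and a [2,3] and not a [1,2] shift; the alkyne makes C6 the most acidic ether carbon, the precursor carries no benzylic ether, and low temperature with a non-nucleophilic amide favours the concerted path.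

Step 20
Reactants: 25 ten-membered cycloalkenynol
Product: 27 C4 iodide, via sodium alkenylalanate 26 (not isolated)
Conditions: NaAlH2(OCH2CH2OCH3)2, THF, 0 °C to rt; I2, THF, −78 °C; aq Na2S2O3 and potassium sodium tartrate
Reagents that add atoms: iodine, II
Why: The C6 alkoxide binds aluminium and delivers hydride to C5, so that aluminium ends on C4 in a five-membered oxaalumole (hydroxyl-directed trans-hydroalumination of a propargylic alcohol), and iodinolysis with retention fixes C3 trans to C6 across the new C4=C5 bond.

Step 21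
Reactants: 27 C4 iodide; 4 (tributylstannyl)methanol
Product: 28 C15,C6-diol
Conditions: Pd(PPh3)4 (10 mol %), CuI (20 mol %), DMF, 50 °C
Reagents that add atoms: none
Why: Stille coupling of the alkenyl iodide with the hydroxymethylstannane replaces iodine by the C15 hydroxymethyl group with retention of alkene geometry, the copper salt speeding transmetalation.

Step 22
Reactants: 28 C15,C6-diol
Product: 29 C15 acetate
Conditions: AcCl (1.1 equiv), 2,4,6-collidine, CH2Cl2, −78 °C
Reagents that add atoms: acetyl chloride, CC(=O)Cl
Why: Acetyl chloride with a hindered pyridine at −78 °C acylates the primary allylic C15 hydroxyl much faster than the hindered secondary C6 hydroxyl (selective acetylation of a primary alcohol).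

Step 23
Reactants: 29 C15 acetate
Product: 30 triol
Conditions: pyridinium p-toluenesulfonate, MeOH, 0 °C to rt
Reagents that add atoms: none
Why: Mild acid methanolysis removes the two TES ethers at C2 and C12 and leaves the secondary TBS ether at C8 and the acetate intact.

Step 24
Reactants: 30 triol
Product: 32 lactone alcohol, via lactol 31 (not isolated)
Conditions: 2,2,6,6-tetramethylpiperidin-1-oxyl (20 mol %), PhI(OAc)2 (2.5 equiv), CH2Cl2, rt
Reagents that add atoms: none
Why: The nitroxyl-catalysed oxidation attacks only the primary allylic C12 hydroxyl, which closes with the C6 hydroxyl to lactol 31 and is oxidised again to the α-methylene-γ-lactone (oxidative lactonisation), O8 being silylated and the secondary C2 hydroxyl reacting far more slowly.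

Step 25
Reactants: 32 lactone alcohol; 33 angelic acid
Product: 35 angelate TBS ether, via mixed anhydride 34 (not isolated)
Conditions: 33, 2,4,6-trichlorobenzoyl chloride, Et3N, toluene, rt; then 32, toluene, 75 °C
Reagents that add atoms: none
Why: Yamaguchi esterification through mixed anhydride 34 without a nucleophilic catalyst acylates the only free hydroxyl, at C2, and is the established way to make angelates without isomerisation to tiglates.

Step 26
Reactants: 35 angelate TBS ether
Product: 36 8-epi alcohol
Conditions: HF·pyridine, pyridine, THF, 0 °C to rt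
Reagents that add atoms: none
Why: Buffered hydrogen fluoride cleaves the secondary silyl ether (fluoride-mediated desilylation) without touching the esters or the lactone.

Step 27
Reactants: 36 8-epi alcohol
Product: 38 target CNP0129394.1, via C8 formate 37 (not isolated)
Conditions: PPh3, diisopropyl azodicarboxylate, HCO2H, THF, 0 °C to rt; then MeOH, aq KHCO3, 0 °C
Reagents that add atoms: formic acid, O=CO
Why: Mitsunobu reaction with formic acid inverts C8 by SN2 displacement of the oxyphosphonium ion to give the (8R) formate 37, whose formyl group is removed by mild methanolysis much faster than acetate, angelate or lactone, which sets the last stereocentre.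

Compound list

1 | propargyl alcohol | C#CCO | starting material
2 | triethyl(prop-2-yn-1-yloxy)silane | C#CCO[Si](CC)(CC)CC | intermediate
3 | methyl 4-(triethylsilyloxy)but-2-ynoate | COC(=O)C#CCO[Si](CC)(CC)CC | intermediate
4 | (tributylstannyl)methanol | CCCC[Sn](CCCC)(CCCC)CO | starting material
5 | tributyl[(4-methoxybenzyloxy)methyl]stannane | CCCC[Sn](CCCC)(CCCC)COCc1ccc(OC)cc1 | intermediate
6 | (4-methoxybenzyloxy)methyllithium | [Li]COCc1ccc(OC)cc1 | intermediate (not isolated)
7 | lithium bis[(4-methoxybenzyloxy)methyl]cuprate | [Li+].COc1ccc(COC[Cu-]COCc2ccc(OC)cc2)cc1 | intermediate (not isolated)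
8 | methyl (Z)-4-(4-methoxybenzyloxy)-3-(triethylsilyloxymethyl)but-2-enoate; ester carbon C8 cis to C12H2OTES, trans to C13H2OPMB | COC(=O)/C=C(/COCc1ccc(OC)cc1)CO[Si](CC)(CC)CC | intermediate
9 | (Z)-4-(4-methoxybenzyloxy)-3-(triethylsilyloxymethyl)but-2-en-1-ol | OC/C=C(/COCc1ccc(OC)cc1)CO[Si](CC)(CC)CC | intermediate
10 | (Z)-4-(4-methoxybenzyloxy)-3-(triethylsilyloxymethyl)but-2-enal | O=C/C=C(/COCc1ccc(OC)cc1)CO[Si](CC)(CC)CC | intermediate
11 | allenylboronic acid pinacol ester | C=C=CB1OC(C)(C)C(C)(C)O1 | starting material
12 | (8S)-enynol: HC1≡C10–C9H2–C8H(OH)–C7H=C11(C12H2OTES)–C13H2OPMB; C8 cis to C12 | C#CC[C@H](O)/C=C(/COCc1ccc(OC)cc1)CO[Si](CC)(CC)CC | intermediate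
13 | (8S)-enyne TBS ether: as 12 with 8-OTBS | C#CC[C@H](O[Si](C)(C)C(C)(C)C)/C=C(/COCc1ccc(OC)cc1)CO[Si](CC)(CC)CC | intermediate
14 | (8S)-ynoate: MeO2C2–C1≡C10–C9H2–C8H(OTBS)–C7H=C11(C12H2OTES)–C13H2OPMB | COC(=O)C#CC[C@H](O[Si](C)(C)C(C)(C)C)/C=C(/COCc1ccc(OC)cc1)CO[Si](CC)(CC)CC | intermediate
15 | (8S)-(1Z)-dienoate: MeO2C2–C1H=C10(CH3)–C9H2–C8H(OTBS)–C7H=C11(C12H2OTES)–C13H2OPMB; C2 cis to C9 | COC(=O)/C=C(/C)C[C@H](O[Si](C)(C)C(C)(C)C)/C=C(/COCc1ccc(OC)cc1)CO[Si](CC)(CC)CC | intermediate
16 | (8S)-dienol: as 15 with C2H2OH | OC/C=C(/C)C[C@H](O[Si](C)(C)C(C)(C)C)/C=C(/COCc1ccc(OC)cc1)CO[Si](CC)(CC)CC | intermediate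
17 | (8S)-dienal: as 15 with C2HO | O=C/C=C(/C)C[C@H](O[Si](C)(C)C(C)(C)C)/C=C(/COCc1ccc(OC)cc1)CO[Si](CC)(CC)CC | intermediate
18 | (2S,8S)-dienynol: HC5≡C4–C3H2–C2H(OH)–C1H=C10(CH3)–C9H2–C8H(OTBS)–C7H=C11(C12H2OTES)–C13H2OPMB; (Z)-C1=C10 | C#CC[C@H](O)/C=C(/C)C[C@H](O[Si](C)(C)C(C)(C)C)/C=C(/COCc1ccc(OC)cc1)CO[Si](CC)(CC)CC | intermediate
19 | C2 TES ether: as 18 with 2-OTES | C#CC[C@H](O[Si](CC)(CC)CC)/C=C(/C)C[C@H](O[Si](C)(C)C(C)(C)C)/C=C(/COCc1ccc(OC)cc1)CO[Si](CC)(CC)CC | intermediate
20 | C13 alcohol: as 19 with C13H2OH | C#CC[C@H](O[Si](CC)(CC)CC)/C=C(/C)C[C@H](O[Si](C)(C)C(C)(C)C)/C=C(/CO)CO[Si](CC)(CC)CC | intermediate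
21 | allylic mesylate: as 19 with C13H2OSO2CH3 | C#CC[C@H](O[Si](CC)(CC)CC)/C=C(/C)C[C@H](O[Si](C)(C)C(C)(C)C)/C=C(/COS(C)(=O)=O)CO[Si](CC)(CC)CC | intermediate (not isolated)
22 | C13 chloride: as 19 with C13H2Cl | C#CC[C@H](O[Si](CC)(CC)CC)/C=C(/C)C[C@H](O[Si](C)(C)C(C)(C)C)/C=C(/CCl)CO[Si](CC)(CC)CC | intermediate
23 | chloro propargylic alcohol: HOC6H2–C5≡C4–C3H2–C2H(OTES)–C1H=C10(CH3)–C9H2–C8H(OTBS)–C7H=C11(C12H2OTES)–C13H2Cl; 2S, 8S | OCC#CC[C@H](O[Si](CC)(CC)CC)/C=C(/C)C[C@H](O[Si](C)(C)C(C)(C)C)/C=C(/CCl)CO[Si](CC)(CC)CC | intermediate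
24 | thirteen-membered propargyl allyl ether (2S,8S): ring O–C6H2–C5≡C4–C3H2–C2H(OTES)–C1H=C10(CH3)–C9H2–C8H(OTBS)–C7H=C11(C12H2OTES)–C13H2; (Z)-C1=C10; C8 trans to C13 | C1C#CC[C@H](O[Si](CC)(CC)CC)/C=C(/C)C[C@H](O[Si](C)(C)C(C)(C)C)/C=C(CO[Si](CC)(CC)CC)/CO1 | intermediate
25 | ten-membered cycloalkenynol (2S,6S,7S,8S): C6–OH, C7 bearing C11(=C13H2)–C12H2OTES, C4≡C5, (Z)-C1=C10, 2-OTES, 8-OTBS; O6 trans to C11, O8 trans to C11 | O[C@@H]1C#CC[C@H](O[Si](CC)(CC)CC)/C=C(/C)C[C@H](O[Si](C)(C)C(C)(C)C)[C@H]1C(=C)CO[Si](CC)(CC)CC | intermediate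
26 | sodium alkenylalanate: aluminium bound to O6 and C4 in a five-membered ring, two 2-methoxyethoxy ligands | [Na+].COCCO[Al-]1(OCCOC)O[C@@H]2/C=C1/C[C@H](O[Si](CC)(CC)CC)/C=C(/C)C[C@H](O[Si](C)(C)C(C)(C)C)[C@H]2C(=C)CO[Si](CC)(CC)CC | intermediate (not isolated)
27 | C4 iodide (2S,6S,7S,8S): as 25 with C4(I)=C5H, iodine cis to C6, C3 trans to C6 | O[C@@H]1/C=C(\I)C[C@H](O[Si](CC)(CC)CC)/C=C(/C)C[C@H](O[Si](C)(C)C(C)(C)C)[C@H]1C(=C)CO[Si](CC)(CC)CC | intermediate
28 | C15,C6-diol (2S,6R,7S,8S): as 27 with C15H2OH in place of iodine | O[C@@H]1/C=C(\CO)C[C@H](O[Si](CC)(CC)CC)/C=C(/C)C[C@H](O[Si](C)(C)C(C)(C)C)[C@H]1C(=C)CO[Si](CC)(CC)CC | intermediate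
29 | C15 acetate (2S,6R,7S,8S) | O[C@@H]1/C=C(\COC(C)=O)C[C@H](O[Si](CC)(CC)CC)/C=C(/C)C[C@H](O[Si](C)(C)C(C)(C)C)[C@H]1C(=C)CO[Si](CC)(CC)CC | intermediate
30 | triol (2S,6R,7S,8S): 2-OH, 6-OH, 12-OH, 8-OTBS, 15-OAc | O[C@@H]1/C=C(\COC(C)=O)C[C@H](O)/C=C(/C)C[C@H](O[Si](C)(C)C(C)(C)C)[C@H]1C(=C)CO | intermediate
31 | lactol: C12 hemiacetal closed on O6, both C12 epimers | C=C1C(O)O[C@@H]2/C=C(\COC(C)=O)C[C@H](O)/C=C(/C)C[C@H](O[Si](C)(C)C(C)(C)C)[C@@H]12 | intermediate (not isolated)
32 | lactone alcohol (2S,6R,7S,8S): trans-fused 6,12-olide with 11(13)-methylene, 2-OH, 8-OTBS, 15-OAc | C=C1C(=O)O[C@@H]2/C=C(\COC(C)=O)C[C@H](O)/C=C(/C)C[C@H](O[Si](C)(C)C(C)(C)C)[C@@H]12 | intermediate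
33 | angelic acid, (Z)-2-methylbut-2-enoic acid | C/C=C(/C)C(=O)O | starting material
34 | mixed anhydride of angelic and 2,4,6-trichlorobenzoic acid | C/C=C(/C)C(=O)OC(=O)c1c(Cl)cc(Cl)cc1Cl | intermediate (not isolated)
35 | angelate TBS ether (2S,6R,7S,8S) | C=C1C(=O)O[C@@H]2/C=C(\COC(C)=O)C[C@H](OC(=O)/C(C)=C\C)/C=C(/C)C[C@H](O[Si](C)(C)C(C)(C)C)[C@@H]12 | intermediate
36 | 8-epi alcohol (2S,6R,7R,8S): target with O8 trans to C11 | C=C1C(=O)O[C@@H]2/C=C(\COC(C)=O)C[C@H](OC(=O)/C(C)=C\C)/C=C(/C)C[C@H](O)[C@@H]12 | intermediate
37 | C8 formate (2S,6R,7R,8R) | C=C1C(=O)O[C@@H]2/C=C(\COC(C)=O)C[C@H](OC(=O)/C(C)=C\C)/C=C(/C)C[C@@H](OC=O)[C@@H]12 | intermediate (not isolated)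
38 | CNP0129394.1 (2S,6R,7R,8R) | C=C1C(=O)O[C@@H]2/C=C(\COC(C)=O)C[C@H](OC(=O)/C(C)=C\C)/C=C(/C)C[C@@H](O)[C@@H]12 | target

Total step count: 27. Longest linear sequence: 26 steps (steps 1, 2 and 4 to 27; step 3 prepares stannane 5).

Steps most likely to fail

Step 19, ring contraction. What may go wrong: proton removal at the allylic ether carbon C13 or at C3, a competing [1,2]-shift through radical-pair recombination, or bond formation on the other face of C7, which would give the 6,7-bis-epimer. The fallback sets out from chloro propargylic alcohol 23, before the ether is closed. Oxidation of the propargylic alcohol with MnO2 in CH2Cl2 gives the chloro ynal F1. CrCl2 in THF at high dilution then turns the allylic chloride into an allylchromium species that adds through its C7 terminus to the C6 aldehyde (intramolecular Nozaki–Hiyama allylation). This forms the same C6–C7 bond and C11=C13 methylene through a six-membered chair, in which the C8-trans-to-C13 geometry again places O6 trans to C11, and it comes back to the route at cycloalkenynol 25.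

Step 21, hydroxymethyl Stille coupling. What may go wrong: transmetalation from the sp3 stannane is slow, so the C4 alkenylpalladium intermediate can insert the nearby C11=C13 alkene (5-exo carbopalladation) or lose iodine by protonolysis. The fallback sets out from iodide 27. Carbonylation with PdCl2(PPh3)2, CO (1 atm) and Et3N in THF traps the alkenylpalladium quickly, and the C6 hydroxyl closes the acyl intermediate to the butenolide F2 (C15 carbonyl bonded to O6). Reduction of F2 with excess i-Bu2AlH in CH2Cl2 (−78 to 0 °C) opens the lactone to the primary C15 and secondary C6 alcohols, which is diol 28, where the route is rejoined.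

Step 27, inversion at C8. What may go wrong: the oxyphosphonium ion at the hindered ring carbinol eliminates toward C9 instead of being displaced, the phosphine adds to the α-methylene lactone, or O8 attacks C12 and moves the lactone during formate cleavage. The fallback sets out from 8-epi alcohol 36. Triflation (Tf2O, pyridine, CH2Cl2, −20 °C) gives the C8 triflate F3, which Bu4N NO2 in toluene displaces with inversion to the (8R) nitrite ester F4 (Lattrell–Dax inversion). The nitrite hydrolyses on aqueous work-up to target 38 without any basic step.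

Further compounds

F1 | step 19 | chloro ynal: OHC6–C5≡C4–C3H2–C2H(OTES)–C1H=C10(CH3)–C9H2–C8H(OTBS)–C7H=C11(C12H2OTES)–C13H2Cl; 2S, 8S | O=CC#CC[C@H](O[Si](CC)(CC)CC)/C=C(/C)C[C@H](O[Si](C)(C)C(C)(C)C)/C=C(/CCl)CO[Si](CC)(CC)CC
F2 | step 21 | butenolide: C15 carbonyl on C4 lactonised to O6, otherwise as 27 | O=C1O[C@@H]2C=C1C[C@H](O[Si](CC)(CC)CC)/C=C(/C)C[C@H](O[Si](C)(C)C(C)(C)C)[C@H]2C(=C)CO[Si](CC)(CC)CC
F3 | step 27 | C8 triflate of 36 | C=C1C(=O)O[C@@H]2/C=C(\COC(C)=O)C[C@H](OC(=O)/C(C)=C\C)/C=C(/C)C[C@H](OS(=O)(=O)C(F)(F)F)[C@@H]12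
F4 | step 27 | (8R) nitrite ester | C=C1C(=O)O[C@@H]2/C=C(\COC(C)=O)C[C@H](OC(=O)/C(C)=C\C)/C=C(/C)C[C@@H](ON=O)[C@@H]12
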